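**The decision.** I must commit to one number for this flask: the share of D in D plus Q, the selectivity, at 2.5 min.

in all of them: E 0.20 M
- west: G 0.020 M; the very flask that is asked about, followed so far
- north: G 0.040 M; run made earlier
- flask: G 0.0200 M; time 2.5 min

- west (time / s: D / %, Q / %): 10.0: 57.7, 4.7; 12.0: 56.6, 7.9; 15.0: 58.5, 9.6; 25.0: 58.3, 11.4; 40.0: 55.2, 13.6; 60.0: 51.3, 18.9
- north (time / min: D / %, Q / %): 0.167: 50.3, 5.3; 0.417: 51.0, 11.6; 0.667: 49.2, 13.0; 1.00: 45.6, 17.4; 1.50: 44.1, 21.0; 2.00: 39.2, 25.1; 2.50: 37.5, 26.6

(standard deviation of a reading: 1 percentage point)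

- the numbers in the tables scatter with a standard deviation of 1 percentage point
- what may be going on: E <-> Q; E <-> D; E + G -> Z

1. share of D in D plus Q at 0.050 s
2. share of D in D plus Q at 2.5 min

**The correction.** The west run is this flask, but it stops at 60.0 s. The north run goes on, with G at 0.200 of the E charge against 0.100. So I treat G as a correction. At equal time, the west share reads 73.1% and the north share 72.4%. The gap is 0.7 percentage points.

**The bracket.** The west reading is my bound from above. My borrowed share is D over D plus Q in the north run at 2.50 min: 58.5%, lower than the 72.4% of that run at 1.00 min. Its scatter is 1.1 points, more than the gap. So I tighten to 56.3% through 60.7%, and I commit to 58.5%.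

**The forecast.** It says 60.5% at 2.5 min, inside my bracket, near the top, and 97% at 0.050 s. Its ground: “West started its Q clock identically”.

**The result.** The flask gives 58.1% at 2.5 min and 92.9% at 0.050 s. The step from E and G to Z makes no difference to the later share. The borrowed share stands 0.40 points above the result, less than its scatter.

    E ⇌ Q (K = 2.79, k = 0.0148 s⁻¹)
    E ⇌ D (K = 2.50, k = 0.195 s⁻¹)
    E + G → Z (k = 8.15 L mol⁻¹ s⁻¹)

**The neighbour.** With 0.0050 M of G, the borrowed share again says 58.5%. The computed flask gives 58.1%, from D 46.1% and Q 33.3%.

(The data were generated by integration from invented constants, noise included.)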